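**Plan**

- The target is numbered as a 3,7-dioxabicyclo[3.3.0]octan-8-one: C8 (lactone C=O), C1 (α to C8), C2 (catechol carbinol), O3, C4H2, C5, C6 (pyrogallol carbinol), O7. It is (1S,2S,5R,6S), cis-fused, with both aryl groups on the convex face.
- Enabling feature: the lactone ring (C8, O7, C6, C5, C1) and the tetrahydrofuran ring (C1, C2, O3, C4, C5) share C1–C5, and C8–C1–C5–C4 is a masked butenolide. Its β-carbon C5 and α-carbon C1 each carry an arylcarbinol carbon (C6, C2), so C5–C6 can come from an aryl acyl-anion equivalent and C1–C2 from an aryl aldehyde.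
- Retrosynthetic cuts, in order: O3–C2 (benzylic ether), C4–H (back to the aldehyde level), O7–C8 (acyl shift back to an acetal oxygen on C4), C6–H, then C1–C2 and C5–C6 together.
- Forward: the three fragments are joined on a 5-menthyloxybutenolide with no ring formed. After ketone unmasking and reduction, the lactone ring arises by acyl migration to the C6 oxygen, and the tetrahydrofuran ring is closed last through a C2 benzylic cation.
- Stereochemistry: the (5R) acetal carbon (from (−)-menthol, by crystallisation) directs C5, C5 directs C1, an oxazaborolidine sets C6, and the cationic closure sets C2. Menthol leaves when C4 is released.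

Key step: step 6

Remark on the chemistry: the aldol carbinol carbon C2 is formed without control. Every compound between the key step and the final ring closure is therefore an epimeric mixture at C2 and is drawn without a descriptor there; the lactol is also a mixture at C4. Lactol 18 and hydroxy aldehyde 17 are ring–chain tautomers: 17 first forms in step 9 and closes to 18, and in step 10 it is simply the reactive open form of 18. TBS = tert-butyldimethylsilyl; menthyl = (1R,2S,5R)-2-isopropyl-5-methylcyclohexyl.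

**Route**

Step 1
Reactants: 1 furfural
Product: 3 5-hydroxyfuran-2(5H)-one (racemic), via furfural endoperoxide 2 (not isolated)
Conditions: O2, visible light, rose bengal (disodium 4,5,6,7-tetrachloro-2',4',5',7'-tetraiodofluorescein, cat.), MeOH, rt
Reagents that add atoms: dioxygen, O=O
Why: Dye-sensitised singlet-oxygen [4+2] cycloaddition to the furan gives endoperoxide 2, whose methanolysis expels the formyl carbon as methyl formate and leaves the γ-hydroxybutenolide (photo-oxygenation of furfural).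

Step 2
Reactants: 3 5-hydroxyfuran-2(5H)-one; 4 (−)-menthol
Product: 6 (5R)-5-[(1R,2S,5R)-menthyloxy]furan-2(5H)-one, via (5S)-menthyloxyfuranone 5 (not isolated)
Conditions: 10-camphorsulfonic acid (CSA, cat.), toluene, reflux, Dean–Stark; crystallisation from hexane at −20 °C, mother liquor re-equilibrated with CSA and recrystallised
Reagents that add atoms: none
Why: Acid-catalysed acetalisation through the furanone oxocarbenium ion gives both acetal epimers, which interconvert under the acid, so crystallisation should drain epimer 5 into the less soluble (5R) acetal 6 (crystallisation-induced diastereomer transformation, chiral-pool auxiliary).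

Step 3
Reactants: 7 3,4,5-trihydroxybenzaldehyde
Product: 8 3,4,5-tris(tert-butyldimethylsilyloxy)benzaldehyde
Conditions: TBSCl, imidazole, DMF, 0 °C to rt
Reagents that add atoms: tert-butyldimethylsilyl chloride, CC(C)(C)[Si](C)(C)Cl
Why: Imidazole-promoted O-silylation of the three phenols is fast and leaves the aldehyde untouched (silyl ether protection).

Step 4
Reactants: 8 3,4,5-tris(tert-butyldimethylsilyloxy)benzaldehyde
Product: 9 2-[3,4,5-tris(tert-butyldimethylsilyloxy)phenyl]-1,3-dithiane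
Conditions: HS(CH2)3SH, BF3·OEt2 (cat.), CH2Cl2, 0 °C
Reagents that add atoms: propane-1,3-dithiol, SCCCS
Why: Lewis-acid-catalysed dithioacetalisation of an aromatic aldehyde is reliable, aryl silyl ethers should tolerate catalytic BF3·OEt2 at 0 °C, and the dithiane turns the future C6 into an acyl-anion equivalent (Corey–Seebach umpolung).

Step 5
Reactants: 10 3,4-dihydroxybenzaldehyde
Product: 11 3,4-bis(tert-butyldimethylsilyloxy)benzaldehyde
Conditions: TBSCl, imidazole, DMF, rt
Reagents that add atoms: tert-butyldimethylsilyl chloride, CC(C)(C)[Si](C)(C)Cl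
Why: The same imidazole-promoted phenol silylation gives a non-enolisable, base-stable aldehyde partner for the aldol step.

Step 6
Reactants: 9 2-[3,4,5-tris(tert-butyldimethylsilyloxy)phenyl]-1,3-dithiane; 6 (5R)-5-[(1R,2S,5R)-menthyloxy]furan-2(5H)-one; 11 3,4-bis(tert-butyldimethylsilyloxy)benzaldehyde
Product: 14 (3S,4R,5R)-3-{[3,4-bis(TBSO)phenyl](hydroxy)methyl}-5-menthyloxy-4-{2-[3,4,5-tris(TBSO)phenyl]-1,3-dithian-2-yl}dihydrofuran-2(3H)-one, via lithiated dithiane 12 (not isolated), via lithium enolate 13 (not isolated)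
Conditions: 9, n-BuLi, THF, −78 to −25 °C; 6, −78 °C; then 11, −78 °C; AcOH quench at −78 °C
Reagents that add atoms: none
Why: Deprotonation of 9 gives the sulfur-stabilised benzylic anion 12, which adds in a Michael reaction to the β-carbon of 6 (C5–C6) to form lithium enolate 13, and 13 is trapped at its α-carbon by aldehyde 11 in an aldol addition (C1–C2); this is the tandem conjugate addition–aldol coupling of dithiane anions, butenolides and aldehydes known from lignan lactone synthesis. No ring is closed in this step. C5 is set by attack on the face of 6 anti to the menthyloxy group at the acetal carbon, C1 is set by approach of the aldehyde anti to the new and very bulky dithianyl group, and the carbinol carbon C2 is not controlled. The step needs 1,4- rather than 1,2-addition, which the soft, delocalised 2-aryldithianyl anion and the unhindered β-carbon should secure. It also needs the enolate to persist until trapped and the aldolate not to revert, which the low temperature, the non-enolisable aldehyde and the cold acetic acid quench should secure. The acetal carbon of 6 is C4 at the aldehyde oxidation level, so 14 holds every carbon of the target.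

Step 7
Reactants: 14 dithianyl aldol lactone
Product: 15 (3S,4R,5R)-3-{[3,4-bis(TBSO)phenyl](hydroxy)methyl}-5-menthyloxy-4-[3,4,5-tris(TBSO)benzoyl]dihydrofuran-2(3H)-one
Conditions: Hg(ClO4)2, CaCO3, THF–H2O (5:1), 0 °C
Reagents that add atoms: water, O
Why: Thiophilic hydrolysis of the dithioacetal assisted by divalent mercury and buffered with CaCO3 should unmask the C6 ketone under near-neutral conditions that spare the aryl silyl ethers, the acylal lactone, the β-hydroxy lactone and the now enolisable C5, which already has the stable all-trans arrangement (dithiane deprotection).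

Step 8
Reactants: 15 aryl ketone
Product: 16 (3S,4S,5R)-3-{[3,4-bis(TBSO)phenyl](hydroxy)methyl}-4-{(S)-hydroxy[3,4,5-tris(TBSO)phenyl]methyl}-5-menthyloxydihydrofuran-2(3H)-one
Conditions: Me-CBS oxazaborolidine [1-methyl-3,3-diphenyltetrahydro-1H,3H-pyrrolo[1,2-c][1,3,2]oxazaborole, 0.3 equiv, using the enantiomer that furnishes the (6S)-carbinol], BH3·SMe2 (2.5 equiv), THF, −20 °C; MeOH quench; used crude
Reagents that add atoms: none
Why: In this Corey–Bakshi–Shibata reduction the aryl ketone should bind the oxazaborolidine with the aryl group as the larger substituent, so hydride transfer from the N-bound borane with the appropriate catalyst enantiomer gives the (6S)-carbinol; the substrate's own bias should be small because both ring carbons flanking C5 carry their substituents on the face remote from C6.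

Step 9
Reactants: 16 (6S)-carbinol
Product: 18 (1S,5S,6S)-2-[3,4-bis(TBSO)phenyl]-4-hydroxy-6-[3,4,5-tris(TBSO)phenyl]-3,7-dioxabicyclo[3.3.0]octan-8-one (lactol), via ring-opened hydroxy aldehyde 17 (not isolated)
Conditions: CSA (0.2 equiv), THF–H2O (10:1), 40 °C
Reagents that add atoms: none
Why: Acid-catalysed translactonisation moves the acyl group from the acetal oxygen to the C6 hydroxyl, turning an activated acylal ester into a normal γ-lactone; the released C4 oxygen collapses with loss of menthol to aldehyde 17, which the C2 hydroxyl, now cis to it, captures as lactol 18, so that no stereocentre is touched, all atoms of 18 stem from 16, and the trans side chains of the old ring become the cis ring fusion.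

Step 10
Reactants: 18 bicyclic lactol
Product: 19 (3S,4R,5S)-3-{[3,4-bis(TBSO)phenyl](hydroxy)methyl}-4-(hydroxymethyl)-5-[3,4,5-tris(TBSO)phenyl]dihydrofuran-2(3H)-one
Conditions: NaBH4, THF–EtOH (4:1), −20 °C; AcOH quench at −20 °C; used crude
Reagents that add atoms: none
Why: Lactol 18 reacts through its open-chain tautomer, the hydroxy aldehyde 17 already met in step 9, which borohydride reduces much faster than the γ-lactone at low temperature (chemoselective aldehyde reduction); the cold acidic quench is meant to protonate the primary alkoxide before it can attack the lactone carbonyl.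

Step 11
Reactants: 19 hydroxymethyl lactone diol
Product: 20 (1S,2S,5R,6S)-2-[3,4-bis(TBSO)phenyl]-6-[3,4,5-tris(TBSO)phenyl]-3,7-dioxabicyclo[3.3.0]octan-8-one
Conditions: BF3·OEt2 (0.2 equiv), 4 Å molecular sieves, CH2Cl2, −20 to 0 °C
Reagents that add atoms: none
Why: Lewis-acid ionisation of the p-silyloxybenzylic alcohol gives one benzylic cation from both C2 epimers, which the C4 hydroxyl captures in a five-membered ring closure (SN1 cycloetherification as used for furofuran lignans); closure with the aryl group on the convex face, trans to the C8 carbonyl carbon, is expected to be favoured and gives (2S).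

Step 12
Reactants: 20 penta-silylated furofuranone
Product: 21 (1S,2S,5R,6S)-2-(3,4-dihydroxyphenyl)-6-(3,4,5-trihydroxyphenyl)-3,7-dioxabicyclo[3.3.0]octan-8-one (target)
Conditions: Bu4NF, AcOH (1:1, 6 equiv each), THF, 0 °C, argon
Reagents that add atoms: none
Why: Fluoride cleaves the five aryl silyl ethers (fluoride desilylation), while the acetic acid buffer and exclusion of air keep the catechol and pyrogallol protonated so that neither oxidation nor quinone methide formation at the two benzylic C–O bonds should occur.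

**Compound list**

1 | furfural (furan-2-carbaldehyde) | O=Cc1ccco1 | starting material
2 | 2,3,7-trioxabicyclo[2.2.1]hept-5-ene-1-carbaldehyde (furfural endoperoxide, racemic) | O=CC12C=CC(OO1)O2 | intermediate
3 | 5-hydroxyfuran-2(5H)-one (racemic) | O=C1C=CC(O)O1 | intermediate
4 | (−)-menthol, (1R,2S,5R)-2-isopropyl-5-methylcyclohexan-1-ol | CC(C)[C@@H]1CC[C@@H](C)C[C@H]1O | starting material
5 | (5S)-5-[(1R,2S,5R)-menthyloxy]furan-2(5H)-one | O=C1C=C[C@@H](O[C@@H]2C[C@H](C)CC[C@H]2C(C)C)O1 | intermediate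
6 | (5R)-5-[(1R,2S,5R)-menthyloxy]furan-2(5H)-one | O=C1C=C[C@H](O[C@@H]2C[C@H](C)CC[C@H]2C(C)C)O1 | intermediate
7 | 3,4,5-trihydroxybenzaldehyde | O=Cc1cc(O)c(O)c(O)c1 | starting material
8 | 3,4,5-tris(tert-butyldimethylsilyloxy)benzaldehyde | O=Cc1cc(O[Si](C)(C)C(C)(C)C)c(O[Si](C)(C)C(C)(C)C)c(O[Si](C)(C)C(C)(C)C)c1 | intermediate
9 | 2-[3,4,5-tris(tert-butyldimethylsilyloxy)phenyl]-1,3-dithiane | C1(c2cc(O[Si](C)(C)C(C)(C)C)c(O[Si](C)(C)C(C)(C)C)c(O[Si](C)(C)C(C)(C)C)c2)SCCCS1 | intermediate
10 | 3,4-dihydroxybenzaldehyde | O=Cc1ccc(O)c(O)c1 | starting material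
11 | 3,4-bis(tert-butyldimethylsilyloxy)benzaldehyde | O=Cc1ccc(O[Si](C)(C)C(C)(C)C)c(O[Si](C)(C)C(C)(C)C)c1 | intermediate
12 | 2-lithio-2-[3,4,5-tris(TBSO)phenyl]-1,3-dithiane | [Li]C1(c2cc(O[Si](C)(C)C(C)(C)C)c(O[Si](C)(C)C(C)(C)C)c(O[Si](C)(C)C(C)(C)C)c2)SCCCS1 | intermediate
13 | lithium enolate of (4R,5R)-5-menthyloxy-4-{2-[3,4,5-tris(TBSO)phenyl]-1,3-dithian-2-yl}dihydrofuran-2(3H)-one | [Li]OC1=C[C@@H](C5(c2cc(O[Si](C)(C)C(C)(C)C)c(O[Si](C)(C)C(C)(C)C)c(O[Si](C)(C)C(C)(C)C)c2)SCCCS5)[C@H](O[C@@H]4C[C@H](C)CC[C@H]4C(C)C)O1 | intermediate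
14 | (3S,4R,5R)-3-{[3,4-bis(TBSO)phenyl](hydroxy)methyl}-5-menthyloxy-4-{2-[3,4,5-tris(TBSO)phenyl]-1,3-dithian-2-yl}dihydrofuran-2(3H)-one (carbinol epimers) | O=C1O[C@@H](O[C@@H]4C[C@H](C)CC[C@H]4C(C)C)[C@H](C5(c2cc(O[Si](C)(C)C(C)(C)C)c(O[Si](C)(C)C(C)(C)C)c(O[Si](C)(C)C(C)(C)C)c2)SCCCS5)[C@H]1C(O)c3ccc(O[Si](C)(C)C(C)(C)C)c(O[Si](C)(C)C(C)(C)C)c3 | intermediate
15 | (3S,4R,5R)-3-{[3,4-bis(TBSO)phenyl](hydroxy)methyl}-5-menthyloxy-4-[3,4,5-tris(TBSO)benzoyl]dihydrofuran-2(3H)-one (carbinol epimers) | O=C1O[C@@H](O[C@@H]4C[C@H](C)CC[C@H]4C(C)C)[C@H](C(=O)c2cc(O[Si](C)(C)C(C)(C)C)c(O[Si](C)(C)C(C)(C)C)c(O[Si](C)(C)C(C)(C)C)c2)[C@H]1C(O)c3ccc(O[Si](C)(C)C(C)(C)C)c(O[Si](C)(C)C(C)(C)C)c3 | intermediate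
16 | (3S,4S,5R)-3-{[3,4-bis(TBSO)phenyl](hydroxy)methyl}-4-{(S)-hydroxy[3,4,5-tris(TBSO)phenyl]methyl}-5-menthyloxydihydrofuran-2(3H)-one (C2 epimers) | O=C1O[C@@H](O[C@@H]4C[C@H](C)CC[C@H]4C(C)C)[C@H]([C@H](O)c2cc(O[Si](C)(C)C(C)(C)C)c(O[Si](C)(C)C(C)(C)C)c(O[Si](C)(C)C(C)(C)C)c2)[C@H]1C(O)c3ccc(O[Si](C)(C)C(C)(C)C)c(O[Si](C)(C)C(C)(C)C)c3 | intermediate
17 | (2S,3S,4S)-4-{[3,4-bis(TBSO)phenyl](hydroxy)methyl}-5-oxo-2-[3,4,5-tris(TBSO)phenyl]tetrahydrofuran-3-carbaldehyde (C2 epimers) | O=C1O[C@H](c2cc(O[Si](C)(C)C(C)(C)C)c(O[Si](C)(C)C(C)(C)C)c(O[Si](C)(C)C(C)(C)C)c2)[C@@H](C=O)[C@H]1C(O)c3ccc(O[Si](C)(C)C(C)(C)C)c(O[Si](C)(C)C(C)(C)C)c3 | intermediate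
18 | (1S,5S,6S)-2-[3,4-bis(TBSO)phenyl]-4-hydroxy-6-[3,4,5-tris(TBSO)phenyl]-3,7-dioxabicyclo[3.3.0]octan-8-one (mixture at C2 and C4) | O=C1O[C@H](c2cc(O[Si](C)(C)C(C)(C)C)c(O[Si](C)(C)C(C)(C)C)c(O[Si](C)(C)C(C)(C)C)c2)[C@H]2C(O)OC(c3ccc(O[Si](C)(C)C(C)(C)C)c(O[Si](C)(C)C(C)(C)C)c3)[C@@H]12 | intermediate
19 | (3S,4R,5S)-3-{[3,4-bis(TBSO)phenyl](hydroxy)methyl}-4-(hydroxymethyl)-5-[3,4,5-tris(TBSO)phenyl]dihydrofuran-2(3H)-one (C2 epimers) | O=C1O[C@H](c2cc(O[Si](C)(C)C(C)(C)C)c(O[Si](C)(C)C(C)(C)C)c(O[Si](C)(C)C(C)(C)C)c2)[C@@H](CO)[C@H]1C(O)c3ccc(O[Si](C)(C)C(C)(C)C)c(O[Si](C)(C)C(C)(C)C)c3 | intermediate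
20 | (1S,2S,5R,6S)-2-[3,4-bis(TBSO)phenyl]-6-[3,4,5-tris(TBSO)phenyl]-3,7-dioxabicyclo[3.3.0]octan-8-one | O=C1O[C@H](c2cc(O[Si](C)(C)C(C)(C)C)c(O[Si](C)(C)C(C)(C)C)c(O[Si](C)(C)C(C)(C)C)c2)[C@H]2CO[C@H](c3ccc(O[Si](C)(C)C(C)(C)C)c(O[Si](C)(C)C(C)(C)C)c3)[C@@H]12 | intermediate
21 | (1S,2S,5R,6S)-2-(3,4-dihydroxyphenyl)-6-(3,4,5-trihydroxyphenyl)-3,7-dioxabicyclo[3.3.0]octan-8-one | O=C1O[C@H](c2cc(O)c(O)c(O)c2)[C@H]2CO[C@H](c3ccc(O)c(O)c3)[C@@H]12 | target

**Step count**

Total: 12 steps. Longest linear sequence: 9 steps (1 → 3 → 6 → 14 → 15 → 16 → 18 → 19 → 20 → 21; the branch from 7 through 8 and 9 is equally long).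

**Steps most likely to fail**

Step 8. The reduction may show poor facial selectivity if the branched ring carbon C5 competes with the aryl group as the larger substituent. The free C2 hydroxyl may also tie up borane and open an uncatalysed background reduction.
- The fallback sets out from 15 and returns at 20. It gives up catalyst control and relies on thermodynamic control at C6.
- Ketone 15 is reduced with NaBH4 and CeCl3·7H2O in MeOH–THF at −78 °C to give 16 together with its C6 epimer, the (6R)-carbinol F2.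
- The mixture is taken through the conditions of steps 9 to 11. F2 should give the 6-epi lactol F3, then the 6-epi hydroxymethyl lactone F4, then the 6-epi furofuranone F5, alongside 20.
- The mixture of 20 and F5 is then exposed to BF3·OEt2 in CH2Cl2 at 0 °C to rt. The benzylic C6–O7 bond of the p-silyloxybenzylic lactone should ionise and reclose to the trans-4,5-disubstituted lactone 20, which is expected to be the more stable arrangement.
- This is the acid-promoted epimerisation of benzylic C–O centres known for furofuran lignans. Residual F5 would be separated and resubmitted.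

Step 10. The lactone may migrate from O7 to the newly formed primary alkoxide at C4. The lactol may also open slowly, forcing warmer and more basic conditions that erode the aryl silyl ethers.
- The fallback sets out from 18 and returns at 20. It keeps O3 bonded to C4 throughout.
- Lactol 18 is treated with Et3SiH and BF3·OEt2 in CH2Cl2 at −78 to −40 °C. This ionic hydrogenation reduces the cyclic oxocarbenium ion at C4 and gives the bicycle directly as 20 together with its C2 epimer, the 2-epi furofuranone F6, with C2 as set in the aldol.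
- After removal of the silane, F6 is equilibrated with BF3·OEt2 in CH2Cl2 at 0 °C through the same benzylic cation as in step 11. It is then separated from 20 and recycled.

Step 6. Trapping of the enolate may be incomplete (proton transfer, or retro-aldol during the quench), and the hindered silyloxy-substituted dithiane may lithiate sluggishly.
- The fallback sets out from 9 and 6 and returns at 14. It separates the two bond formations.
- The conjugate addition is quenched with AcOH at −78 °C to isolate the (4R,5R)-conjugate adduct F1.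
- F1 is deprotonated with LiN(iPr)2 in THF at −78 °C, transmetallated with ZnCl2, and treated with an excess of aldehyde 11. The zinc aldolate is less prone to reversal, and the aldehyde again adds anti to the dithianyl group to give 14.

**Further compounds**

F1 | step 6 | (4R,5R)-5-menthyloxy-4-{2-[3,4,5-tris(TBSO)phenyl]-1,3-dithian-2-yl}dihydrofuran-2(3H)-one | O=C1C[C@@H](C5(c2cc(O[Si](C)(C)C(C)(C)C)c(O[Si](C)(C)C(C)(C)C)c(O[Si](C)(C)C(C)(C)C)c2)SCCCS5)[C@H](O[C@@H]4C[C@H](C)CC[C@H]4C(C)C)O1
F2 | step 8 | (3S,4S,5R)-3-{[3,4-bis(TBSO)phenyl](hydroxy)methyl}-4-{(R)-hydroxy[3,4,5-tris(TBSO)phenyl]methyl}-5-menthyloxydihydrofuran-2(3H)-one | O=C1O[C@@H](O[C@@H]4C[C@H](C)CC[C@H]4C(C)C)[C@H]([C@@H](O)c2cc(O[Si](C)(C)C(C)(C)C)c(O[Si](C)(C)C(C)(C)C)c(O[Si](C)(C)C(C)(C)C)c2)[C@H]1C(O)c3ccc(O[Si](C)(C)C(C)(C)C)c(O[Si](C)(C)C(C)(C)C)c3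
F3 | step 8 | (1S,5S,6R)-2-[3,4-bis(TBSO)phenyl]-4-hydroxy-6-[3,4,5-tris(TBSO)phenyl]-3,7-dioxabicyclo[3.3.0]octan-8-one | O=C1O[C@@H](c2cc(O[Si](C)(C)C(C)(C)C)c(O[Si](C)(C)C(C)(C)C)c(O[Si](C)(C)C(C)(C)C)c2)[C@H]2C(O)OC(c3ccc(O[Si](C)(C)C(C)(C)C)c(O[Si](C)(C)C(C)(C)C)c3)[C@@H]12
F4 | step 8 | (3S,4R,5R)-3-{[3,4-bis(TBSO)phenyl](hydroxy)methyl}-4-(hydroxymethyl)-5-[3,4,5-tris(TBSO)phenyl]dihydrofuran-2(3H)-one | O=C1O[C@@H](c2cc(O[Si](C)(C)C(C)(C)C)c(O[Si](C)(C)C(C)(C)C)c(O[Si](C)(C)C(C)(C)C)c2)[C@@H](CO)[C@H]1C(O)c3ccc(O[Si](C)(C)C(C)(C)C)c(O[Si](C)(C)C(C)(C)C)c3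
F5 | step 8 | (1S,2S,5R,6R)-2-[3,4-bis(TBSO)phenyl]-6-[3,4,5-tris(TBSO)phenyl]-3,7-dioxabicyclo[3.3.0]octan-8-one | O=C1O[C@@H](c2cc(O[Si](C)(C)C(C)(C)C)c(O[Si](C)(C)C(C)(C)C)c(O[Si](C)(C)C(C)(C)C)c2)[C@H]2CO[C@H](c3ccc(O[Si](C)(C)C(C)(C)C)c(O[Si](C)(C)C(C)(C)C)c3)[C@@H]12
F6 | step 10 | (1S,2R,5R,6S)-2-[3,4-bis(TBSO)phenyl]-6-[3,4,5-tris(TBSO)phenyl]-3,7-dioxabicyclo[3.3.0]octan-8-one | O=C1O[C@H](c2cc(O[Si](C)(C)C(C)(C)C)c(O[Si](C)(C)C(C)(C)C)c(O[Si](C)(C)C(C)(C)C)c2)[C@H]2CO[C@@H](c3ccc(O[Si](C)(C)C(C)(C)C)c(O[Si](C)(C)C(C)(C)C)c3)[C@@H]12
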